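**Plan**
1. Cuts (germacranolide numbering): the C4–O epoxide; C9–C10 (ring closure, followed by an oxygen shift from C9 to C14); the C8 ester and C7–C8; then the oxane is opened in one stroke at C3–C4 and O–C1; last C7–C11 and C4–C15.
2. Enabling feature: the oxane ring O–C1–C2–C3–C4–C5 has an exocyclic carbon (C15) on C4 next to the C5–O carbon, and C1 is a reduced ketal carbon. It is therefore a 2-alkoxy-5-methylene-oxane, the product of a redox-neutral ruthenium coupling of a propargylic alcohol (C15≡C4–C5–OH) with an allylic alcohol (C3=C2–C1–OH) followed by ketalization.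
3. Forward order: γ-lactone first, then the oxane (key step, then ketal reduction), then the C8/C9 unit, then the ten-membered carbocycle (eight-membered oxacycle), last the enal and the epoxide.
4. Stereochemistry: C5 and C6 from L-threitol; C1 by axial hydride delivery (2,6-cis); C7 by addition anti to the C5 branch on the butenolide; C8 by a chair Barbier addition followed by Mitsunobu inversion; C4 by exo-face epoxidation; the C9=C10 geometry by the ring.

Key step: step 11

Remark: carbon numbers are those of the germacranolide skeleton (C1 and C5 = ether carbons, C4 = spiro carbon, C6 = lactone carbinol carbon, C7 = lactone β-carbon, C8 = ester carbinol carbon, C9=C10 = ring alkene, C11–C13 = methylene-lactone carbons, C14 = formyl carbon, C15 = epoxide CH2).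

**Step 1**
Reactants: 1 (4S,5S)-2,2-dimethyl-1,3-dioxolane-4,5-dimethanol (2,3-O-isopropylidene-L-threitol)
Product: 2 [(4S,5S)-5-({[tert-butyl(dimethyl)silyl]oxy}methyl)-2,2-dimethyl-1,3-dioxolan-4-yl]methanol
Conditions: NaH (1.0 equiv), THF, 0 °C; then t-BuMe2SiCl (1.0 equiv), 0 °C → rt
Reagents that add atoms: tert-butyldimethylsilyl chloride, CC(C)(C)[Si](C)(C)Cl
Why: Monosilylation of the C2-symmetric diol through its mono-sodium alkoxide (McDougal protocol) should differentiate the two equivalent termini without touching the stereocentres.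

**Step 2**
Reactants: 2 [(4S,5S)-5-({[tert-butyl(dimethyl)silyl]oxy}methyl)-2,2-dimethyl-1,3-dioxolan-4-yl]methanol
Product: 3 (4R,5S)-5-({[tert-butyl(dimethyl)silyl]oxy}methyl)-2,2-dimethyl-1,3-dioxolane-4-carbaldehyde
Conditions: PhI(OAc)2 (1.1 equiv), TEMPO (10 mol %), CH2Cl2, rt
Reagents that add atoms: none
Why: TEMPO/oxoammonium oxidation of the primary alcohol should stop at the aldehyde under neutral conditions, so the α-alkoxy centre of the trans-dioxolane is not epimerised.

**Step 3**
Reactants: 3 (4R,5S)-5-({[tert-butyl(dimethyl)silyl]oxy}methyl)-2,2-dimethyl-1,3-dioxolane-4-carbaldehyde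
Product: 4 tert-butyl{[(4S,5S)-5-ethynyl-2,2-dimethyl-1,3-dioxolan-4-yl]methoxy}dimethylsilane
Conditions: dimethyl (1-diazo-2-oxopropyl)phosphonate (1.3 equiv), K2CO3 (2 equiv), MeOH, 0 °C → rt
Reagents that add atoms: dimethyl (1-diazo-2-oxopropyl)phosphonate, CC(=O)C(=[N+]=[N-])P(=O)(OC)OC
Why: Seyferth–Gilbert homologation under Ohira–Bestmann conditions should turn the formyl carbon into the internal alkyne carbon (future C4) and add the terminal carbon (future C15); the mild base leaves the thermodynamically preferred trans-dioxolane intact.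

**Step 4**
Reactants: 4 tert-butyl{[(4S,5S)-5-ethynyl-2,2-dimethyl-1,3-dioxolan-4-yl]methoxy}dimethylsilane
Product: 5 [(4S,5S)-5-ethynyl-2,2-dimethyl-1,3-dioxolan-4-yl]methanol
Conditions: Bu4NF (1.1 equiv), THF, 0 °C
Reagents that add atoms: none
Why: Fluoride-induced desilylation should free the primary alcohol without affecting the acetonide or the alkyne.

**Step 5**
Reactants: 5 [(4S,5S)-5-ethynyl-2,2-dimethyl-1,3-dioxolan-4-yl]methanol
Product: 6 (4R,5S)-5-ethynyl-2,2-dimethyl-1,3-dioxolane-4-carbaldehyde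
Conditions: PhI(OAc)2 (1.1 equiv), TEMPO (10 mol %), CH2Cl2, rt
Reagents that add atoms: none
Why: TEMPO/oxoammonium oxidation should give the α-alkoxy aldehyde (its carbonyl carbon is the future C7) without over-oxidation or epimerisation.

**Step 6**
Reactants: 6 (4R,5S)-5-ethynyl-2,2-dimethyl-1,3-dioxolane-4-carbaldehyde; 7 methyl acrylate
Product: 8 methyl 2-{[(4S,5S)-5-ethynyl-2,2-dimethyl-1,3-dioxolan-4-yl](hydroxy)methyl}prop-2-enoate (carbinol epimers)
Conditions: DABCO (50 mol %), 7 (5 equiv), 1,4-dioxane/H2O (1:1), rt, several days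
Reagents that add atoms: none
Why: Morita–Baylis–Hillman reaction of the activated α-alkoxy aldehyde should install C11, C12 and C13 in one step; the new carbinol centre (C7) needs no control because it becomes sp2 in step 13.

**Step 7**
Reactants: 8 methyl 2-{[(4S,5S)-5-ethynyl-2,2-dimethyl-1,3-dioxolan-4-yl](hydroxy)methyl}prop-2-enoate
Product: 9 (5R)-4-hydroxy-5-[(1S)-1-hydroxyprop-2-yn-1-yl]-3-methylideneoxolan-2-one (C4 epimers)
Conditions: CF3CO2H/H2O (4:1), 0 °C → rt
Reagents that add atoms: none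
Why: Acid hydrolysis of the acetonide frees the C5 and C6 hydroxyls and the C6 hydroxyl should lactonise onto the methyl ester (5-exo-trig, γ-lactone preferred over the δ-lactone), leaving the propargylic C5 hydroxyl free; C5 and C6 keep the L-threitol configuration.

**Step 8**
Reactants: 10 prop-2-yn-1-ol
Product: 11 2-iodoprop-2-en-1-ol
Conditions: NaI (1.2 equiv), Me3SiCl (1.2 equiv), H2O (0.6 equiv), MeCN, rt
Reagents that add atoms: sodium iodide, [Na+].[I-]
Why: Markovnikov hydroiodination of the terminal alkyne by hydrogen iodide generated in the flask should give the 2-iodoalkene.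

**Step 9**
Reactants: 11 2-iodoprop-2-en-1-ol
Product: 12 2-iodoprop-2-enal
Conditions: MnO2 (10 equiv), CH2Cl2, rt; filtered, solution used at once
Reagents that add atoms: none
Why: Allylic oxidation with MnO2 should give the sensitive α-iodo enal under neutral conditions.

**Step 10**
Reactants: 12 2-iodoprop-2-enal
Product: 13 2-iodopenta-1,4-dien-3-ol (racemic)
Conditions: CH2=CHMgBr (1.1 equiv), THF, −78 °C; then H2O
Reagents that add atoms: vinylmagnesium bromide, C=C[Mg]Br
Why: 1,2-Addition of the vinyl Grignard reagent to the enal should give the bis-allylic alcohol; its carbinol centre needs no control because it is oxidised in step 11.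

**Step 11**
Reactants: 9 (5R)-4-hydroxy-5-[(1S)-1-hydroxyprop-2-yn-1-yl]-3-methylideneoxolan-2-one; 13 2-iodopenta-1,4-dien-3-ol (2 equiv)
Product: 16 (5S)-4-hydroxy-5-[(2S)-6-(1-iodoethenyl)-6-methoxy-3-methylideneoxan-2-yl]-3-methylideneoxolan-2-one (anomers), via hydroxy enone 14 (not isolated), via hemiketal 15 (not isolated)
Conditions: CpRu(MeCN)3PF6 (10 mol %), acetone, rt; then MeOH, PPTS (10 mol %), rt, same flask
Reagents that add atoms: methanol, CO
Why: The cationic CpRu fragment binds the terminal alkyne of 9 and the monosubstituted vinyl group of 13 and couples them oxidatively to a ruthenacyclopentene, which forms the C3–C4 bond at the internal alkyne carbon; β-hydride elimination of the carbinol hydrogen and C–H reductive elimination then release the exocyclic C4=C15 alkene and an enol that tautomerises to the C1 ketone 14. The closest known reaction type is the ruthenium-catalysed coupling of terminal alkynes with allylic alcohols to γ,δ-unsaturated ketones, which with propargylic alcohols gives 2-alkoxy-5-methylene-oxanes. The C5 hydroxyl adds to the C1 carbonyl (6-exo-trig) and closes the oxane as hemiketal 15, and acid-catalysed exchange with methanol, with loss of water, fixes the O–C1 bond as the mixed ketal 16. The only new stereocentre, the ketal carbon C1, forms as an anomeric mixture under thermodynamic control and is reset in step 12; C5 and C6 are not touched. The step needs branched regioselectivity at the alkyne, which the coordinating propargylic hydroxyl should secure, and chemoselectivity for the monosubstituted alkene of 13, which should hold because the 1-iodovinyl group and the electron-poor 1,1-disubstituted methylene-lactone alkene do not readily enter the ruthenacycle.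

**Step 12**
Reactants: 16 (5S)-4-hydroxy-5-[(2S)-6-(1-iodoethenyl)-6-methoxy-3-methylideneoxan-2-yl]-3-methylideneoxolan-2-one
Product: 17 (5S)-4-hydroxy-5-[(2S,6R)-6-(1-iodoethenyl)-3-methylideneoxan-2-yl]-3-methylideneoxolan-2-one (2,6-cis oxane; lactone C4 epimers)
Conditions: Et3SiH (3 equiv), BF3·OEt2 (1.5 equiv), CH2Cl2, −78 → −40 °C
Reagents that add atoms: none
Why: Ionic hydrogenation of the ketal (Kishi-type reduction): the Lewis acid gives the oxocarbenium ion and the silane delivers hydride axially, so the 1-iodoethenyl group should end up equatorial and cis to the C5 substituent, which sets C1.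

**Step 13**
Reactants: 17 (5S)-4-hydroxy-5-[(2S,6R)-6-(1-iodoethenyl)-3-methylideneoxan-2-yl]-3-methylideneoxolan-2-one
Product: 18 (5S)-3-(bromomethyl)-5-[(2S,6R)-6-(1-iodoethenyl)-3-methylideneoxan-2-yl]furan-2(5H)-one
Conditions: NBS (1.2 equiv), Me2S (1.4 equiv), CH2Cl2, −20 → 0 °C
Reagents that add atoms: N-bromosuccinimide, O=C1CCC(=O)N1Br
Why: Corey–Kim-type activation of the Baylis–Hillman alcohol and bromide attack with allylic transposition (SN2′) should give the conjugated bromomethyl butenolide under neutral conditions; both C7 epimers converge.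

**Step 14**
Reactants: 18 (5S)-3-(bromomethyl)-5-[(2S,6R)-6-(1-iodoethenyl)-3-methylideneoxan-2-yl]furan-2(5H)-one; 19 2,2-dimethoxyacetaldehyde
Product: 20 (4R,5S)-4-[(1R)-1-hydroxy-2,2-dimethoxyethyl]-5-[(2S,6R)-6-(1-iodoethenyl)-3-methylideneoxan-2-yl]-3-methylideneoxolan-2-one
Conditions: In powder (1.5 equiv), 19 (commercial aqueous solution, 3 equiv), THF/H2O (1:1), rt
Reagents that add atoms: none
Why: Indium-mediated Barbier allylation: the allylindium reacts through its γ-carbon (C7), which regenerates the α-methylene lactone; attack should occur on the butenolide face anti to the C6 oxanyl group (trans-lactone), and the chair transition state of the E-locked allyl unit should give the anti carbinol, that is the C8 epimer of the target, which step 15 inverts.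

**Step 15**
Reactants: 20 (4R,5S)-4-[(1R)-1-hydroxy-2,2-dimethoxyethyl]-5-[(2S,6R)-6-(1-iodoethenyl)-3-methylideneoxan-2-yl]-3-methylideneoxolan-2-one; 21 methacrylic acid
Product: 22 (1S)-1-{(2S,3S)-2-[(2S,6R)-6-(1-iodoethenyl)-3-methylideneoxan-2-yl]-4-methylidene-5-oxooxolan-3-yl}-2,2-dimethoxyethyl 2-methylprop-2-enoate
Conditions: PPh3 (2 equiv), DIAD (2 equiv), toluene, 0 °C → rt
Reagents that add atoms: none
Why: Mitsunobu esterification: the C8 alkoxyphosphonium ion is displaced by methacrylate with inversion (SN2), which should install the ester and correct C8 in one operation.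

**Step 16**
Reactants: 22 (1S)-1-{(2S,3S)-2-[(2S,6R)-6-(1-iodoethenyl)-3-methylideneoxan-2-yl]-4-methylidene-5-oxooxolan-3-yl}-2,2-dimethoxyethyl 2-methylprop-2-enoate
Product: 23 (1S)-1-{(2S,3S)-2-[(2S,6R)-6-(1-iodoethenyl)-3-methylideneoxan-2-yl]-4-methylidene-5-oxooxolan-3-yl}-2-oxoethyl 2-methylprop-2-enoate
Conditions: Et3SiOTf (2 equiv), 2,6-lutidine (3 equiv), CH2Cl2, 0 °C; then H2O
Reagents that add atoms: water, O
Why: Silyl triflate/lutidine acetal cleavage goes through a pyridinium intermediate that water hydrolyses to the aldehyde under nearly neutral conditions, so the exocyclic alkene, the methylene lactone and the α-acyloxy centre should survive.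

**Step 17**
Reactants: 23 (1S)-1-{(2S,3S)-2-[(2S,6R)-6-(1-iodoethenyl)-3-methylideneoxan-2-yl]-4-methylidene-5-oxooxolan-3-yl}-2-oxoethyl 2-methylprop-2-enoate
Product: 24 (1R,5S,6S,7R,8S)-9-hydroxy-8-(methacryloyloxy)-1,5-epoxygermacra-4(15),10(14),11(13)-trien-12,6-olide (C9 epimers)
Conditions: CrCl2 (8 equiv), NiCl2 (2 mol %), DMSO/THF, rt, slow addition, 0.002 M
Reagents that add atoms: none
Why: Nozaki–Hiyama–Kishi reaction: nickel-catalysed activation of the alkenyl iodide, transfer to trivalent chromium and chemoselective 1,2-addition to the aldehyde should close the eight-membered oxacycle (ten-membered carbocycle) between C10 and C9; the new C9 carbinol centre is removed in step 18.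

**Step 18**
Reactants: 24 (1R,5S,6S,7R,8S)-9-hydroxy-8-(methacryloyloxy)-1,5-epoxygermacra-4(15),10(14),11(13)-trien-12,6-olide
Product: 25 (1R,5S,6S,7R,8R,9Z)-14-hydroxy-8-(methacryloyloxy)-1,5-epoxygermacra-4(15),9,11(13)-trien-12,6-olide
Conditions: Ph3SiOReO3 (5 mol %), Et2O, 0 °C
Reagents that add atoms: none
Why: Rhenium-oxo-catalysed 1,3-transposition of the allylic alcohol ([3,3] shift of the perrhenate ester) should move oxygen from C9 to C14 and the double bond into the ring (C9=C10), where it can only be ring-cis and is the more substituted alkene.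

**Step 19**
Reactants: 25 (1R,5S,6S,7R,8R,9Z)-14-hydroxy-8-(methacryloyloxy)-1,5-epoxygermacra-4(15),9,11(13)-trien-12,6-olide
Product: 26 (1R,5S,6S,7R,8R,9E)-8-(methacryloyloxy)-14-oxo-1,5-epoxygermacra-4(15),9,11(13)-trien-12,6-olide
Conditions: MnO2 (15 equiv), CH2Cl2, rt
Reagents that add atoms: none
Why: Chemoselective oxidation of the primary allylic alcohol with MnO2 should give the enal without touching the esters or the exocyclic alkenes, and the ring-cis C9=C10 geometry is kept.

**Step 20**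
Reactants: 26 (1R,5S,6S,7R,8R,9E)-8-(methacryloyloxy)-14-oxo-1,5-epoxygermacra-4(15),9,11(13)-trien-12,6-olide
Product: 27 (1R,4R,5R,6S,7R,8R,9E)-8-(methacryloyloxy)-14-oxo-1,5:4,15-diepoxygermacra-9,11(13)-dien-12,6-olide (target)
Conditions: dimethyldioxirane (1.1 equiv, acetone solution), CH2Cl2, −20 °C
Reagents that add atoms: dimethyldioxirane, CC1(C)OO1
Why: Dioxirane epoxidation should take only the electron-rich 1,1-disubstituted C4=C15 alkene (the enal, methacrylate and methylene-lactone alkenes are electron-poor) and attack the exo face of the oxabicyclo[5.3.1] core, anti to the C5–C6 bond, which sets C4.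

**Compound list**
1 | (4S,5S)-2,2-dimethyl-1,3-dioxolane-4,5-dimethanol (2,3-O-isopropylidene-L-threitol) | OC[C@@H]1OC(C)(C)O[C@H]1CO | starting material
2 | [(4S,5S)-5-({[tert-butyl(dimethyl)silyl]oxy}methyl)-2,2-dimethyl-1,3-dioxolan-4-yl]methanol | OC[C@@H]1OC(C)(C)O[C@H]1CO[Si](C)(C)C(C)(C)C | intermediate
3 | (4R,5S)-5-({[tert-butyl(dimethyl)silyl]oxy}methyl)-2,2-dimethyl-1,3-dioxolane-4-carbaldehyde | O=C[C@@H]1OC(C)(C)O[C@H]1CO[Si](C)(C)C(C)(C)C | intermediate
4 | tert-butyl{[(4S,5S)-5-ethynyl-2,2-dimethyl-1,3-dioxolan-4-yl]methoxy}dimethylsilane | C#C[C@@H]1OC(C)(C)O[C@H]1CO[Si](C)(C)C(C)(C)C | intermediate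
5 | [(4S,5S)-5-ethynyl-2,2-dimethyl-1,3-dioxolan-4-yl]methanol | C#C[C@@H]1OC(C)(C)O[C@H]1CO | intermediate
6 | (4R,5S)-5-ethynyl-2,2-dimethyl-1,3-dioxolane-4-carbaldehyde | C#C[C@@H]1OC(C)(C)O[C@H]1C=O | intermediate
7 | methyl acrylate | C=CC(=O)OC | starting material
8 | methyl 2-{[(4S,5S)-5-ethynyl-2,2-dimethyl-1,3-dioxolan-4-yl](hydroxy)methyl}prop-2-enoate (carbinol epimers) | C#C[C@@H]1OC(C)(C)O[C@H]1C(O)C(=C)C(=O)OC | intermediate
9 | (5R)-4-hydroxy-5-[(1S)-1-hydroxyprop-2-yn-1-yl]-3-methylideneoxolan-2-one (C4 epimers) | C#C[C@H](O)[C@H]1OC(=O)C(=C)C1O | intermediate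
10 | prop-2-yn-1-ol | C#CCO | starting material
11 | 2-iodoprop-2-en-1-ol | C=C(I)CO | intermediate
12 | 2-iodoprop-2-enal | C=C(I)C=O | intermediate
13 | 2-iodopenta-1,4-dien-3-ol (racemic) | C=CC(O)C(I)=C | intermediate
14 | (5R)-4-hydroxy-5-[(1S)-1-hydroxy-6-iodo-2-methylidene-5-oxohept-6-en-1-yl]-3-methylideneoxolan-2-one (not isolated) | C=C(I)C(=O)CCC(=C)[C@H](O)[C@H]1OC(=O)C(=C)C1O | intermediate
15 | (5S)-4-hydroxy-5-[(2S)-6-hydroxy-6-(1-iodoethenyl)-3-methylideneoxan-2-yl]-3-methylideneoxolan-2-one (not isolated) | C=C(I)C1(O)CCC(=C)[C@H](O1)[C@H]1OC(=O)C(=C)C1O | intermediate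
16 | (5S)-4-hydroxy-5-[(2S)-6-(1-iodoethenyl)-6-methoxy-3-methylideneoxan-2-yl]-3-methylideneoxolan-2-one (anomers) | C=C(I)C1(OC)CCC(=C)[C@H](O1)[C@H]1OC(=O)C(=C)C1O | intermediate
17 | (5S)-4-hydroxy-5-[(2S,6R)-6-(1-iodoethenyl)-3-methylideneoxan-2-yl]-3-methylideneoxolan-2-one (lactone C4 epimers) | C=C(I)[C@H]1CCC(=C)[C@H](O1)[C@H]1OC(=O)C(=C)C1O | intermediate
18 | (5S)-3-(bromomethyl)-5-[(2S,6R)-6-(1-iodoethenyl)-3-methylideneoxan-2-yl]furan-2(5H)-one | C=C(I)[C@H]1CCC(=C)[C@H](O1)[C@H]1OC(=O)C(CBr)=C1 | intermediate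
19 | 2,2-dimethoxyacetaldehyde | COC(OC)C=O | starting material
20 | (4R,5S)-4-[(1R)-1-hydroxy-2,2-dimethoxyethyl]-5-[(2S,6R)-6-(1-iodoethenyl)-3-methylideneoxan-2-yl]-3-methylideneoxolan-2-one | C=C(I)[C@H]1CCC(=C)[C@H](O1)[C@H]1OC(=O)C(=C)[C@@H]1[C@@H](O)C(OC)OC | intermediate
21 | methacrylic acid | C=C(C)C(=O)O | starting material
22 | (1S)-1-{(2S,3S)-2-[(2S,6R)-6-(1-iodoethenyl)-3-methylideneoxan-2-yl]-4-methylidene-5-oxooxolan-3-yl}-2,2-dimethoxyethyl 2-methylprop-2-enoate | C=C(I)[C@H]1CCC(=C)[C@H](O1)[C@H]1OC(=O)C(=C)[C@@H]1[C@H](OC(=O)C(C)=C)C(OC)OC | intermediate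
23 | (1S)-1-{(2S,3S)-2-[(2S,6R)-6-(1-iodoethenyl)-3-methylideneoxan-2-yl]-4-methylidene-5-oxooxolan-3-yl}-2-oxoethyl 2-methylprop-2-enoate | C=C(I)[C@H]1CCC(=C)[C@H](O1)[C@H]1OC(=O)C(=C)[C@@H]1[C@H](OC(=O)C(C)=C)C=O | intermediate
24 | (1R,5S,6S,7R,8S)-9-hydroxy-8-(methacryloyloxy)-1,5-epoxygermacra-4(15),10(14),11(13)-trien-12,6-olide (C9 epimers) | C=C(C)C(=O)O[C@@H]1C(O)C(=C)[C@H]2CCC(=C)[C@H](O2)[C@H]2OC(=O)C(=C)[C@@H]21 | intermediate
25 | (1R,5S,6S,7R,8R,9Z)-14-hydroxy-8-(methacryloyloxy)-1,5-epoxygermacra-4(15),9,11(13)-trien-12,6-olide | C=C(C)C(=O)O[C@@H]1/C=C(/CO)[C@H]2CCC(=C)[C@H](O2)[C@H]2OC(=O)C(=C)[C@@H]21 | intermediate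
26 | (1R,5S,6S,7R,8R,9E)-8-(methacryloyloxy)-14-oxo-1,5-epoxygermacra-4(15),9,11(13)-trien-12,6-olide | C=C(C)C(=O)O[C@@H]1/C=C(/C=O)[C@H]2CCC(=C)[C@H](O2)[C@H]2OC(=O)C(=C)[C@@H]21 | intermediate
27 | (1R,4R,5R,6S,7R,8R,9E)-8-(methacryloyloxy)-14-oxo-1,5:4,15-diepoxygermacra-9,11(13)-dien-12,6-olide (CNP0257628.1) | C=C(C)C(=O)O[C@@H]1/C=C(/C=O)[C@H]2CC[C@@]3(CO3)[C@H](O2)[C@H]2OC(=O)C(=C)[C@@H]21 | target

**Step count and risks**
Total: 20 steps. Longest linear sequence: 17 steps (steps 1–7 and 11–20, from 1); steps 8–10 are a three-step branch to 13.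

The three steps most likely to fail:

1. Step 17 (oligomerisation instead of closure of the strained bridged ring, or migration of the methacryloyl group to the new C9 alkoxide). The fallback exchanges the order of the two carbonyl additions and closes the carbocycle at C7–C8 by an intramolecular indium Barbier allylation. It sets out from 17 and returns at 24. Silylation of the C7 hydroxyl (Et3SiCl, imidazole) gives the C7 triethylsilyl ether F1. Intermolecular Nozaki–Hiyama–Kishi coupling with anhydrous 19 (freed from water by extraction and distillation; CrCl2, NiCl2 cat.) gives the C9 carbinol F2. TBSOTf/2,6-lutidine gives the bis-silyl ether F3. PPTS in MeOH removes only the triethylsilyl group and gives the C7 alcohol F4. NBS/Me2S gives the bromomethyl butenolide F5. Et3SiOTf/2,6-lutidine, then water, frees the C8 aldehyde F6. Indium in THF/H2O at high dilution should close the ring to the macrocyclic C8 carbinol F7, expected as in step 14 with C7 trans to C5 and C8 epimeric to the target. Mitsunobu esterification with 21 as in step 15 gives the methacrylate F8. HF·pyridine removes the C9 silyl group and returns 24.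

2. Step 15 (slow SN2 displacement at the hindered C8 carbinol, elimination, or conjugate addition of the phosphine to the methylene lactone). The fallback inverts C8 by oxidation and reduction. It sets out from 20 and returns at 22. Dess–Martin periodinane gives the C8 ketone F9. NaBH4/CeCl3 at −78 °C should reduce it under Felkin–Anh control (hydride anti to the C6 branch) to the epimeric alcohol F10. Acylation with methacrylic anhydride (DMAP, Et3N) gives 22 with retention.

3. Step 18 (unfavourable position of the transposition equilibrium, or ionisation of the allylic system by the oxophilic catalyst). The fallback replaces the oxo-metal shift by an SNi′ chlorination and an N-oxide oxidation. It sets out from 24 and returns at 26, so step 19 is not needed. SOCl2 in Et2O at 0 °C gives, with allylic transposition, the primary allylic chloride F11. N-Methylmorpholine N-oxide in MeCN (Ganem oxidation) converts it into enal 26.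

**Further compounds**
F1 | step 17 | C7 triethylsilyl ether of 17 (ring stereocentres as in 17) | C=C(I)[C@H]1CCC(=C)[C@H](O1)[C@H]1OC(=O)C(=C)C1O[Si](CC)(CC)CC
F2 | step 17 | 5-{(2S,6R)-6-[3-hydroxy-4,4-dimethoxybut-1-en-2-yl]-3-methylideneoxan-2-yl}-3-methylidene-4-[(triethylsilyl)oxy]oxolan-2-one (C9 carbinol epimers; lactone as in 17) | C=C(C(O)C(OC)OC)[C@H]1CCC(=C)[C@H](O1)[C@H]1OC(=O)C(=C)C1O[Si](CC)(CC)CC
F3 | step 17 | C9 tert-butyldimethylsilyl ether of F2 | C=C(C(O[Si](C)(C)C(C)(C)C)C(OC)OC)[C@H]1CCC(=C)[C@H](O1)[C@H]1OC(=O)C(=C)C1O[Si](CC)(CC)CC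
F4 | step 17 | C7 alcohol obtained from F3 by loss of the triethylsilyl group | C=C(C(O[Si](C)(C)C(C)(C)C)C(OC)OC)[C@H]1CCC(=C)[C@H](O1)[C@H]1OC(=O)C(=C)C1O
F5 | step 17 | (5S)-3-(bromomethyl)-5-{(2S,6R)-6-[3-(tert-butyldimethylsilyloxy)-4,4-dimethoxybut-1-en-2-yl]-3-methylideneoxan-2-yl}furan-2(5H)-one | C=C(C(O[Si](C)(C)C(C)(C)C)C(OC)OC)[C@H]1CCC(=C)[C@H](O1)[C@H]1OC(=O)C(CBr)=C1
F6 | step 17 | C8 aldehyde obtained from F5 by acetal cleavage | C=C(C(O[Si](C)(C)C(C)(C)C)C=O)[C@H]1CCC(=C)[C@H](O1)[C@H]1OC(=O)C(CBr)=C1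
F7 | step 17 | 9-(tert-butyldimethylsilyloxy)-8-hydroxy-1,5-epoxygermacra-4(15),10(14),11(13)-trien-12,6-olide, C8 epimeric to the target, other centres as in 24 | O[C@H]1C(O[Si](C)(C)C(C)(C)C)C(=C)[C@H]2CCC(=C)[C@H](O2)[C@H]2OC(=O)C(=C)[C@@H]21
F8 | step 17 | C9 tert-butyldimethylsilyl ether of 24 | C=C(C)C(=O)O[C@@H]1C(O[Si](C)(C)C(C)(C)C)C(=C)[C@H]2CCC(=C)[C@H](O2)[C@H]2OC(=O)C(=C)[C@@H]21
F9 | step 15 | (4S,5S)-4-(2,2-dimethoxyacetyl)-5-[(2S,6R)-6-(1-iodoethenyl)-3-methylideneoxan-2-yl]-3-methylideneoxolan-2-one | C=C(I)[C@H]1CCC(=C)[C@H](O1)[C@H]1OC(=O)C(=C)[C@@H]1C(=O)C(OC)OC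
F10 | step 15 | (4R,5S)-4-[(1S)-1-hydroxy-2,2-dimethoxyethyl]-5-[(2S,6R)-6-(1-iodoethenyl)-3-methylideneoxan-2-yl]-3-methylideneoxolan-2-one (C8 epimer of 20) | C=C(I)[C@H]1CCC(=C)[C@H](O1)[C@H]1OC(=O)C(=C)[C@@H]1[C@H](O)C(OC)OC
F11 | step 18 | (1R,5S,6S,7R,8R,9E)-14-chloro-8-(methacryloyloxy)-1,5-epoxygermacra-4(15),9,11(13)-trien-12,6-olide | C=C(C)C(=O)O[C@@H]1/C=C(/CCl)[C@H]2CCC(=C)[C@H](O2)[C@H]2OC(=O)C(=C)[C@@H]21
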